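Follow one molecule of substrate through the flask, and at each fork ask how likely it is to stand on either side.

substrate 0.40 M; time 12 h

    substrate ⇌ target (K1 = 1.6, k1 = 0.0652 /min)
    substrate ⇌ isomer of the product A (K2 = 2.47, k2 = 0.0299 /min)
    substrate ⇌ third isomer (K3 = 1.8, k3 = 0.0259 /min)
    target → over-reaction product (k4 = 6.47 × 10⁻⁵ /min)
    target ⇌ isomer of the product B (K5 = 1.2, k5 = 0.0157 /min)

1. at 12 h, what has stopped the reaction, if anything has (forward and back rates have come level / it is still moving / all of the substrate has reacted)
2. how much of the substrate has reacted by 12 h
3. how much target there is at 12 h, in percent of the substrate charged
4. how much isomer of the product A there is at 12 h, in percent of the substrate charged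
5. how much isomer of the product B there is at 12 h, in percent of the substrate charged

- the reaction counts as stopped when no species that holds the substrate changes by six tenths of a point or more over the second half of the time
- what has gone from substrate into another species counts as reacted, even if it can come back
- run time (flask): 12 h

Weigh the forms against substrate, whose weight is 1: target 1.6, isomer of the product A 2.47, third isomer 1.8, and isomer of the product B, which lies behind target, 1.92. These weights sum to 8.79. Target's weight over that sum gives 18.2 %: the residence share, the fraction of its time a molecule spends as target once the forks have evened out. This is thermodynamic control.

Turn the charge first. The share holds no charge, so by hand, with the time held, a smaller or larger charge leaves every fraction where it is.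

Turn the time next. By their own step alone, target and isomer of the product B relax more slowly than substrate and target, with a half-life of 0.401 h, short against the run. Target's half-life by that step alone towards over-reaction product is 180 h, long against the run, so by hand this leak takes 0.848 % of the charge by 12 h. Of that, 0.42 percentage points falls in the second half, against a stop mark of 0.6 of a point. At 120 h the same leak would reach 8.13 %.

So I commit to a stopped flask with conversion 88.7 %, target 18.0 %, isomer of the product A 27.9 % and isomer of the product B 21.7 %.

The forecast says “the isomers are effectively equilibrated” and answers: forward and back rates have come level, conversion 88.7 %, target 18.05 %, isomer of the product A 27.9 % and isomer of the product B 21.65 %. Its leak is about 0.9 % where mine is 0.848 %.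

The flask answers: forward and back rates have come level, conversion 88.7 %, target 18.0 %, isomer of the product A 27.9 % and isomer of the product B 21.6 %. In this flask, nearly all of the conversion at 12 h stood at 0.546 h. Isomer of the product B went from 17.1 % at 1.20 h to 21.5 % at 6.00 h, while the net turnover into over-reaction product reached 0.869 % by 12 h. Left ten times as long, the flask leaves the forecast's figures: at 120 h isomer of the product A reads 25.8 % against the forecast's 27.9 %, and over-reaction product reads 8.14 %.

For the neighbour flask with 0.10 M of substrate, the share less the leak again gives target 18.0 % of its charge. Computed, the neighbour flask holds target at 18.0 % of its charge.

The constants used here are invented; what happens was integrated by code.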